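**Plan**

- Retrosynthetic cuts, in order: the S–O bond of the sulfate; the ring A C5–Br bond (back to C–H through a boronate); the aromaticity and the C3–Br bond of ring A (back to a 2-aryloxycyclohexane-1,3-dione); the ring A C1–C2 bond (intramolecular Claisen condensation of a 6-aryloxy-5-oxohexanoate); the O–CH2 bond to ring B; the aryl ether bond between rings B and C.
- Enabling feature: in ring A (C1 OSO3H, C2 ether O to ring B, C3 Br, C5 Br) the ether-bearing C2 sits between C1–O and C3–Br, and these two carbons are the two carbonyl carbons of a symmetric 2-aryloxycyclohexane-1,3-dione. The crowded A–O–B ether can therefore be made by SN2 at a CH2 group before ring A exists.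
- Forward order: rings B and C are bought as arenes and joined by iodonium O-arylation; after demethylation the keto ester chain is attached by O-alkylation; ring A then closes as a saturated dione, becomes the bromoenone, is aromatised, brominated at C5 through C–H borylation, and sulfated.
- Stereochemistry: the target is achiral and has no stereocentre, so nothing has to be controlled.

Key step: step 7

Assumption 1: the target is taken as the free aryl hydrogen sulfate as drawn; it is released from its pyridinium salt by cation exchange in the last step and is best kept cold.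
Assumption 2: tribromination of guaiacol is taken to occupy C4 and C6 (para and ortho to OH) and C5 (para to OMe), leaving the least activated C3–H.

**Route**

Step 1
Reactants: 1 guaiacol (2-methoxyphenol)
Product: 2 2,3,4-tribromo-6-methoxyphenol (4,5,6-tribromoguaiacol)
Conditions: Br2 (3.1 equiv), AcOH, 15 °C to 60 °C
Reagents that add atoms: bromine, BrBr
Why: Electrophilic aromatic bromination in which the hydroxyl group should direct two bromines to its para and ortho positions and the methoxy group the third to its para position, leaving only the C–H next to OMe.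

Step 2
Reactants: 3 2,4-dibromo-1-iodobenzene
Product: 5 (2,4-dibromophenyl)(2,4,6-trimethoxyphenyl)iodonium 4-methylbenzenesulfonate, via hydroxy(tosyloxy)iodoarene 4 (not isolated)
Conditions: mCPBA, TsOH·H2O, MeCN, 77 °C; then 1,3,5-trimethoxybenzene, 77 °C
Reagents that add atoms: 1,3,5-trimethoxybenzene, COc1cc(OC)cc(OC)c1; 4-methylbenzenesulfonic acid monohydrate, Cc1ccc(cc1)S(=O)(=O)O.O; mCPBA (3-chloroperoxybenzoic acid, its oxygen is held only in 4), O=C(OO)c1cccc(Cl)c1
Why: One-pot diaryliodonium salt synthesis, in which peracid oxidation of the aryl iodide should give a Koser-type trivalent-iodine species that undergoes electrophilic aromatic substitution on the electron-rich trimethoxybenzene.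

Step 3
Reactants: 2 2,3,4-tribromo-6-methoxyphenol; 5 (2,4-dibromophenyl)(2,4,6-trimethoxyphenyl)iodonium 4-methylbenzenesulfonate
Product: 6 1,2,3-tribromo-4-(2,4-dibromophenoxy)-5-methoxybenzene
Conditions: K2CO3, MeCN, 50 °C
Reagents that add atoms: none
Why: Metal-free O-arylation of a phenoxide with a diaryliodonium salt (ligand coupling at trivalent iodine), in which the electron-rich trimethoxyphenyl group should stay on iodine as the dummy ligand while the electron-poor, ortho-substituted dibromophenyl group is transferred to the crowded phenoxide.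

Step 4
Reactants: 6 1,2,3-tribromo-4-(2,4-dibromophenoxy)-5-methoxybenzene
Product: 7 3,4,5-tribromo-2-(2,4-dibromophenoxy)phenol
Conditions: BBr3, CH2Cl2, −78 °C to rt; then H2O
Reagents that add atoms: none
Why: Lewis acid-mediated demethylation of an aryl methyl ether (boron coordination, then SN2 attack of bromide on the methyl group), which should leave the diaryl ether bond and the C–Br bonds untouched.

Step 5
Reactants: 8 methyl 5-chloro-5-oxopentanoate
Product: 10 methyl 6-bromo-5-oxohexanoate, via methyl 6-diazo-5-oxohexanoate 9 (not isolated)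
Conditions: TMSCHN2 (2 equiv), MeCN/THF, 0 °C to rt; then 48% aq. HBr, 0 °C
Reagents that add atoms: trimethylsilyldiazomethane, C[Si](C)(C)C=[N+]=[N-]; hydrogen bromide, Br
Why: Acylation of the diazoalkane by the acid chloride (Arndt–Eistert-type diazoketone synthesis) followed by protonation of the diazo carbon and displacement of N2 by bromide should place bromine only on the new terminal carbon.

Step 6
Reactants: 7 3,4,5-tribromo-2-(2,4-dibromophenoxy)phenol; 10 methyl 6-bromo-5-oxohexanoate
Product: 11 methyl 6-[3,4,5-tribromo-2-(2,4-dibromophenoxy)phenoxy]-5-oxohexanoate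
Conditions: K2CO3, acetone, 40 °C
Reagents that add atoms: none
Why: Williamson ether synthesis by SN2 displacement at the primary, carbonyl-activated CH2Br, which should be fast enough even for the weakly nucleophilic, ortho-aryloxy-substituted phenoxide of 7.

Step 7
Reactants: 11 methyl 6-[3,4,5-tribromo-2-(2,4-dibromophenoxy)phenoxy]-5-oxohexanoate
Product: 12 2-[3,4,5-tribromo-2-(2,4-dibromophenoxy)phenoxy]cyclohexane-1,3-dione
Conditions: KOtBu (2.2 equiv), THF (0.02 M), 0 °C to rt; then 1 M HCl
Reagents that add atoms: none
Why: KOtBu should remove a proton from the oxygen-bearing methylene C6 of 11, the most acidic carbon because both the ketone and the aryloxy group stabilise the anion, and the enolate carbon then adds to the ester carbonyl and the tetrahedral intermediate expels methoxide, forming the ring A C1–C2 bond; the closest known reaction is the intramolecular Claisen (Dieckmann-type) condensation of 5-oxohexanoates to cyclohexane-1,3-diones. The six-membered carbocycle closes in the 6-(enolendo)-exo-trig mode, since the ketone carbon of the enolate lies inside the new ring and the ester carbonyl oxygen outside it, and this mode is favoured. No stereocentre is created, because C2 of the symmetric dione is not stereogenic and the product is largely enolised. The step needs regioselective C–C bond formation, and the chain secures it: the C4 enolate or the ester enolate could only close four-membered rings, so C6 onto C1 is the only productive pairing. Deprotonation of the acidic dione by the base present drains the equilibrium, and high dilution should suppress intermolecular aldol and Claisen reactions. Aryl bromides and diaryl ethers are expected to be inert to KOtBu in THF at or below room temperature.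

Step 8
Reactants: 12 2-[3,4,5-tribromo-2-(2,4-dibromophenoxy)phenoxy]cyclohexane-1,3-dione
Product: 13 3-bromo-2-[3,4,5-tribromo-2-(2,4-dibromophenoxy)phenoxy]cyclohex-2-en-1-one
Conditions: (COBr)2, DMF (cat.), CH2Cl2, 0 °C to rt
Reagents that add atoms: oxalyl bromide, O=C(Br)C(=O)Br
Why: Vilsmeier-type activation of the enol oxygen of the 1,3-dione followed by addition–elimination of bromide should give the β-bromoenone, and because the dione is symmetric either carbonyl leads to the same C1–O/C3–Br pattern.

Step 9
Reactants: 13 3-bromo-2-[3,4,5-tribromo-2-(2,4-dibromophenoxy)phenoxy]cyclohex-2-en-1-one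
Product: 14 3-bromo-2-[3,4,5-tribromo-2-(2,4-dibromophenoxy)phenoxy]phenol
Conditions: DDQ (1.2 equiv), TsOH·H2O (10 mol%), 1,4-dioxane, 100 °C
Reagents that add atoms: none
Why: Quinone dehydrogenation of a cyclohexenone, in which acid-catalysed enolisation and hydride abstraction by DDQ should give a dienone that tautomerises to the phenol, with aromatisation as the driving force.

Step 10
Reactants: 14 3-bromo-2-[3,4,5-tribromo-2-(2,4-dibromophenoxy)phenoxy]phenol
Product: 15 [3-bromo-2-[3,4,5-tribromo-2-(2,4-dibromophenoxy)phenoxy]phenoxy]tri(propan-2-yl)silane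
Conditions: TIPSOTf, 2,6-lutidine, CH2Cl2, 0 °C to rt
Reagents that add atoms: triisopropylsilyl trifluoromethanesulfonate, CC(C)[Si](OS(=O)(=O)C(F)(F)F)(C(C)C)C(C)C
Why: Silylation of the phenol with a silyl triflate and a hindered pyridine base should give a bulky silyl ether that withstands the next two steps and further shields ring A C6.

Step 11
Reactants: 15 [3-bromo-2-[3,4,5-tribromo-2-(2,4-dibromophenoxy)phenoxy]phenoxy]tri(propan-2-yl)silane
Product: 16 2-[3-bromo-4-[3,4,5-tribromo-2-(2,4-dibromophenoxy)phenoxy]-5-[tri(propan-2-yl)silyloxy]phenyl]-4,4,5,5-tetramethyl-1,3,2-dioxaborolane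
Conditions: B2pin2 (1.0 equiv), [Ir(OMe)(cod)]2 (2.5 mol%), 4,4'-di-tert-butyl-2,2'-bipyridine (5 mol%), THF, 80 °C
Reagents that add atoms: bis(pinacolato)diboron, CC1(C)OB(OC1(C)C)B1OC(C)(C)C(C)(C)O1
Why: Iridium-catalysed aromatic C–H borylation is governed by sterics, and ring A C5 is the only C–H of 15 with hydrogen on both neighbouring carbons, while aryl bromides are tolerated by this catalyst.

Step 12
Reactants: 16 2-[3-bromo-4-[3,4,5-tribromo-2-(2,4-dibromophenoxy)phenoxy]-5-[tri(propan-2-yl)silyloxy]phenyl]-4,4,5,5-tetramethyl-1,3,2-dioxaborolane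
Product: 17 [3,5-dibromo-2-[3,4,5-tribromo-2-(2,4-dibromophenoxy)phenoxy]phenoxy]tri(propan-2-yl)silane
Conditions: CuBr2 (3 equiv), MeOH/THF/H2O, 80 °C
Reagents that add atoms: CuBr2 (copper dibromide), Br[Cu]Br
Why: Copper-mediated bromodeboronation of an arylboronate ester (transmetalation to divalent copper, then C–Br bond formation) should replace boron at its own carbon and so fix bromine at ring A C5.

Step 13
Reactants: 17 [3,5-dibromo-2-[3,4,5-tribromo-2-(2,4-dibromophenoxy)phenoxy]phenoxy]tri(propan-2-yl)silane
Product: 18 3,5-dibromo-2-[3,4,5-tribromo-2-(2,4-dibromophenoxy)phenoxy]phenol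
Conditions: TBAF, AcOH, THF, 0 °C
Reagents that add atoms: none
Why: Fluoride-mediated cleavage of the aryl silyl ether, driven by Si–F bond formation, should free the phenol, with AcOH buffering the phenoxide.

Step 14
Reactants: 18 3,5-dibromo-2-[3,4,5-tribromo-2-(2,4-dibromophenoxy)phenoxy]phenol
Product: 20 bromoiesol A sulfate, via pyridinium aryl sulfate 19 (not isolated)
Conditions: SO3·pyridine, pyridine, 50 °C; then Dowex 50W (H+ form), MeOH/H2O, 0 °C
Reagents that add atoms: sulfur trioxide–pyridine complex, [O-]S(=O)(=O)[n+]1ccccc1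
Why: O-Sulfation of the phenol by the SO3·pyridine complex should give the pyridinium aryl sulfate, and a sulfonic acid resin then exchanges pyridinium for a proton.

**Compound list**

1 | guaiacol (2-methoxyphenol) | COc1ccccc1O | starting material
2 | 2,3,4-tribromo-6-methoxyphenol | COc1cc(Br)c(Br)c(Br)c1O | intermediate
3 | 2,4-dibromo-1-iodobenzene | Brc1ccc(I)c(Br)c1 | starting material
4 | 2,4-dibromo-1-[hydroxy(tosyloxy)iodo]benzene | Cc1ccc(cc1)S(=O)(=O)OI(O)c1ccc(Br)cc1Br | intermediate (not isolated)
5 | (2,4-dibromophenyl)(2,4,6-trimethoxyphenyl)iodonium 4-methylbenzenesulfonate | COc1cc(OC)c([I+]c2ccc(Br)cc2Br)c(OC)c1.Cc1ccc(cc1)S(=O)(=O)[O-] | intermediate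
6 | 1,2,3-tribromo-4-(2,4-dibromophenoxy)-5-methoxybenzene | COc1cc(Br)c(Br)c(Br)c1Oc1ccc(Br)cc1Br | intermediate
7 | 3,4,5-tribromo-2-(2,4-dibromophenoxy)phenol | Oc1cc(Br)c(Br)c(Br)c1Oc1ccc(Br)cc1Br | intermediate
8 | methyl 5-chloro-5-oxopentanoate | COC(=O)CCCC(Cl)=O | starting material
9 | methyl 6-diazo-5-oxohexanoate | COC(=O)CCCC(=O)C=[N+]=[N-] | intermediate (not isolated)
10 | methyl 6-bromo-5-oxohexanoate | COC(=O)CCCC(=O)CBr | intermediate
11 | methyl 6-[3,4,5-tribromo-2-(2,4-dibromophenoxy)phenoxy]-5-oxohexanoate | COC(=O)CCCC(=O)COc1cc(Br)c(Br)c(Br)c1Oc1ccc(Br)cc1Br | intermediate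
12 | 2-[3,4,5-tribromo-2-(2,4-dibromophenoxy)phenoxy]cyclohexane-1,3-dione (drawn as the diketo tautomer) | O=C1CCCC(=O)C1Oc1cc(Br)c(Br)c(Br)c1Oc1ccc(Br)cc1Br | intermediate
13 | 3-bromo-2-[3,4,5-tribromo-2-(2,4-dibromophenoxy)phenoxy]cyclohex-2-en-1-one | O=C1CCCC(Br)=C1Oc1cc(Br)c(Br)c(Br)c1Oc1ccc(Br)cc1Br | intermediate
14 | 3-bromo-2-[3,4,5-tribromo-2-(2,4-dibromophenoxy)phenoxy]phenol | Oc1cccc(Br)c1Oc1cc(Br)c(Br)c(Br)c1Oc1ccc(Br)cc1Br | intermediate
15 | [3-bromo-2-[3,4,5-tribromo-2-(2,4-dibromophenoxy)phenoxy]phenoxy]tri(propan-2-yl)silane | CC(C)[Si](Oc1cccc(Br)c1Oc1cc(Br)c(Br)c(Br)c1Oc1ccc(Br)cc1Br)(C(C)C)C(C)C | intermediate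
16 | 2-[3-bromo-4-[3,4,5-tribromo-2-(2,4-dibromophenoxy)phenoxy]-5-[tri(propan-2-yl)silyloxy]phenyl]-4,4,5,5-tetramethyl-1,3,2-dioxaborolane | CC(C)[Si](Oc1cc(B2OC(C)(C)C(C)(C)O2)cc(Br)c1Oc1cc(Br)c(Br)c(Br)c1Oc1ccc(Br)cc1Br)(C(C)C)C(C)C | intermediate
17 | [3,5-dibromo-2-[3,4,5-tribromo-2-(2,4-dibromophenoxy)phenoxy]phenoxy]tri(propan-2-yl)silane | CC(C)[Si](Oc1cc(Br)cc(Br)c1Oc1cc(Br)c(Br)c(Br)c1Oc1ccc(Br)cc1Br)(C(C)C)C(C)C | intermediate
18 | 3,5-dibromo-2-[3,4,5-tribromo-2-(2,4-dibromophenoxy)phenoxy]phenol | Oc1cc(Br)cc(Br)c1Oc1cc(Br)c(Br)c(Br)c1Oc1ccc(Br)cc1Br | intermediate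
19 | pyridinium 3,5-dibromo-2-[3,4,5-tribromo-2-(2,4-dibromophenoxy)phenoxy]phenyl sulfate | [O-]S(=O)(=O)Oc1cc(Br)cc(Br)c1Oc1cc(Br)c(Br)c(Br)c1Oc1ccc(Br)cc1Br.c1cc[nH+]cc1 | intermediate (not isolated)
20 | bromoiesol A sulfate, 3,5-dibromo-2-[3,4,5-tribromo-2-(2,4-dibromophenoxy)phenoxy]phenyl hydrogen sulfate | O=S(=O)(O)Oc1cc(Br)cc(Br)c1Oc1cc(Br)c(Br)c(Br)c1Oc1ccc(Br)cc1Br | target

**Step count**

Total: 14 steps. Longest linear sequence: 12 steps from guaiacol (steps 1, 3, 4, 6 to 14); steps 2 and 5 each make a side fragment in one operation.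

**Steps most likely to fail, with fallbacks**

Step 9. Hydride abstraction from the electron-poor bromoenone may stall, or the phenol may be oxidised further as it forms. The fallback replaces direct dehydrogenation by selenation and selenoxide elimination. Setting out from bromoenone 13, kinetic deprotonation at the α' position C6 with LiN(SiMe3)2 in THF at −78 °C and trapping with PhSeCl would give racemic 3-bromo-6-(phenylselanyl)-2-[3,4,5-tribromo-2-(2,4-dibromophenoxy)phenoxy]cyclohex-2-en-1-one F1. This amide base is too weak to metalate the bromoarene rings. Oxidation with H2O2 and pyridine in CH2Cl2 at 0 °C would give the selenoxide 6-(benzeneseleninyl)-3-bromo-2-[3,4,5-tribromo-2-(2,4-dibromophenoxy)phenoxy]cyclohex-2-en-1-one F2. Its syn-elimination and enolisation of the dienone formed would deliver phenol 14, where the route is rejoined.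

Step 11. Site selectivity may erode through borylation next to an oxygen on ring C, or the catalyst may be lost to oxidative addition into one of the six C–Br bonds. The fallback places the bromine by electrophilic substitution after the phenol oxygen has been deactivated. Setting out from phenol 14, mesylation (MsCl, Et3N, CH2Cl2) would give 3-bromo-2-[3,4,5-tribromo-2-(2,4-dibromophenoxy)phenoxy]phenyl methanesulfonate F3. With the sulfonate no longer donating, NBS (1.0 equiv) in CF3CO2H with catalytic H2SO4 should be steered by the diaryl ether oxygen of ring A to its free para position C5, giving 3,5-dibromo-2-[3,4,5-tribromo-2-(2,4-dibromophenoxy)phenoxy]phenyl methanesulfonate F4. KOH in MeOH/THF at 60 °C followed by acidification would cleave the sulfonate and return the route at phenol 18, so that 15 to 17 are not needed.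

Step 7. Intermolecular aldol or Claisen condensation may outrun ring closure, or the base may degrade the keto ester. The fallback brings in ring A as a preformed dione and makes the A–O–B bond by carbene O–H insertion. Setting out from phenol 7, 2-diazocyclohexane-1,3-dione F5 (from cyclohexane-1,3-dione by diazo transfer with 4-acetamidobenzenesulfonyl azide and Et3N) would be decomposed with Rh2(OAc)4 (1 mol%) in 1,2-dichloroethane at 80 °C in the presence of 7. O–H insertion of the rhodium carbene should give dione 12 directly, where the route is rejoined; steps 5 and 6 would then not be needed.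

**Further compounds**

F1 | step 9 | 3-bromo-6-(phenylselanyl)-2-[3,4,5-tribromo-2-(2,4-dibromophenoxy)phenoxy]cyclohex-2-en-1-one (racemic) | O=C1C([Se]c2ccccc2)CCC(Br)=C1Oc1cc(Br)c(Br)c(Br)c1Oc1ccc(Br)cc1Br
F2 | step 9 | 6-(benzeneseleninyl)-3-bromo-2-[3,4,5-tribromo-2-(2,4-dibromophenoxy)phenoxy]cyclohex-2-en-1-one (mixture of diastereomers) | O=C1C([Se](=O)c2ccccc2)CCC(Br)=C1Oc1cc(Br)c(Br)c(Br)c1Oc1ccc(Br)cc1Br
F3 | step 11 | 3-bromo-2-[3,4,5-tribromo-2-(2,4-dibromophenoxy)phenoxy]phenyl methanesulfonate | CS(=O)(=O)Oc1cccc(Br)c1Oc1cc(Br)c(Br)c(Br)c1Oc1ccc(Br)cc1Br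
F4 | step 11 | 3,5-dibromo-2-[3,4,5-tribromo-2-(2,4-dibromophenoxy)phenoxy]phenyl methanesulfonate | CS(=O)(=O)Oc1cc(Br)cc(Br)c1Oc1cc(Br)c(Br)c(Br)c1Oc1ccc(Br)cc1Br
F5 | step 7 | 2-diazocyclohexane-1,3-dione | O=C1CCCC(=O)C1=[N+]=[N-]
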